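**Plan**
1. Cuts: C11=C12 (last C–C bond, Wittig) gives a C15 triol aldehyde and a C25 ylide. The sp–sp2 bond C8'–C9' of the C25 unit is then cut to the C11 ring alkyne and a C14 tetraenynal (C10 dialdehyde + C4 phosphonate). Both rings go back to one enol triflate of (4R,6R)-actinol.
2. Enabling feature: C9' carries the C19' methyl and lies between the C7'≡C8' triple bond and the C10'=C11' double bond. C8'–C9'(CH3)=C10'H is therefore the syn adduct of the alkyne C8'–H across a C19'H3–C9'≡C10' triple bond, which the C12 formyl group polarises through the C11'=C12' to C13=C14 tetraene. One catalytic, by-product-free event forms the bond and fixes 9'E, a geometry that later equilibration next to a triple bond could not be trusted to restore.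
3. Forward order: actinol → enol triflate → (a) ethynylcyclohexene, (b) ester → allylic alcohol → syn-epoxide → trans-5,6-diol → C15 dienal. C14 ynal + alkyne → C25 aldehyde → alcohol → phosphonium salt; Wittig; desilylation. No ring is formed; both six-membered rings come from actinol.
4. Stereochemistry: C3 and C3' from C4 of actinol; C6 from reagent-controlled Sharpless epoxidation and C5 from invertive hydrolysis of that epoxide; 9'E from syn carbopalladation; the other E bonds from HWE/Wittig steps and the all-E C10 dialdehyde.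

Key step: step 6

Remark: positions are given in carotenoid numbering (C1–C20 for the triol half, primed for the acetylenic half); compounds 1, 9 and 21 are taken as catalogue chemicals, 21 as its commercial E/Z mixture.

**Route**

Step 1
Reactants: 1 (4R,6R)-4-hydroxy-2,2,6-trimethylcyclohexan-1-one
Product: 2 (4R,6R)-4-[(tert-butyldimethylsilyl)oxy]-2,2,6-trimethylcyclohexan-1-one
Conditions: TBSCl, imidazole, DMF, rt
Reagents that add atoms: tert-butyldimethylsilyl chloride, CC(C)(C)[Si](C)(C)Cl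
Why: Standard silyl ether protection of the secondary alcohol, needed because the next step uses a strong amide base; no stereocentre is touched.

Step 2
Reactants: 2 (4R,6R)-4-[(tert-butyldimethylsilyl)oxy]-2,2,6-trimethylcyclohexan-1-one
Product: 4 (4R)-4-[(tert-butyldimethylsilyl)oxy]-2,6,6-trimethylcyclohex-1-en-1-yl trifluoromethanesulfonate, via lithium enolate 3 (not isolated)
Conditions: LiN(iPr)2, THF, −78 °C; PhNTf2, −78 °C to rt
Reagents that add atoms: N-phenylbis(trifluoromethanesulfonimide), O=S(=O)(N(c1ccccc1)S(=O)(=O)C(F)(F)F)C(F)(F)F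
Why: The ketone has a single α-hydrogen, so deprotonation and O-triflation (enol triflate formation) can give only the tetrasubstituted enol triflate; the methyl-bearing stereocentre is erased on purpose and the carbinol centre (later C3 and C3') is untouched.

Step 3
Reactants: 4 (4R)-4-[(tert-butyldimethylsilyl)oxy]-2,6,6-trimethylcyclohex-1-en-1-yl trifluoromethanesulfonate; 5 ethynylmagnesium bromide
Product: 6 tert-butyl{[(1R)-4-ethynyl-3,5,5-trimethylcyclohex-3-en-1-yl]oxy}dimethylsilane
Conditions: 5, ZnBr2, THF, 0 °C; then 4, Pd(PPh3)4 (5 mol%), THF, rt to 50 °C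
Reagents that add atoms: none
Why: Negishi coupling: oxidative addition of zerovalent palladium to the enol triflate and transmetalation from ethynylzinc bromide give the terminal enyne directly, installing C7' and C8' without an alkyne protecting group.

Step 4
Reactants: 7 1-bromobut-2-yne
Product: 8 diethyl but-2-yn-1-ylphosphonate
Conditions: P(OEt)3, neat, 120 °C
Reagents that add atoms: triethyl phosphite, CCOP(OCC)OCC
Why: Michaelis–Arbuzov reaction of a reactive propargylic bromide; the volatile alkyl bromide formed leaves the mixture and drives the reaction.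

Step 5
Reactants: 8 diethyl but-2-yn-1-ylphosphonate; 9 (2E,4E,6E)-2,7-dimethylocta-2,4,6-trienedial
Product: 11 (2E,4E,6E,8E)-2,7-dimethyldodeca-2,4,6,8-tetraen-10-ynal, via sodium phosphonate carbanion 10 (not isolated)
Conditions: NaN(SiMe3)2, THF, −78 °C; added to 9 (3 equiv), −78 to 0 °C
Reagents that add atoms: none
Why: Horner–Wadsworth–Emmons olefination of one formyl group of the symmetrical dialdehyde (used in excess to suppress double condensation); the propargylic phosphonate anion should form the new C11'=C12' bond E, as is usual for phosphonate anions with α-branched enals.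

Step 6
Reactants: 6 tert-butyl{[(1R)-4-ethynyl-3,5,5-trimethylcyclohex-3-en-1-yl]oxy}dimethylsilane; 11 (2E,4E,6E,8E)-2,7-dimethyldodeca-2,4,6,8-tetraen-10-ynal
Product: 12 (2E,4E,6E,8E,10E)-13-[(4R)-4-[(tert-butyldimethylsilyl)oxy]-2,6,6-trimethylcyclohex-1-en-1-yl]-2,7,11-trimethyltrideca-2,4,6,8,10-pentaen-12-ynal
Conditions: Pd(OAc)2 (5 mol%), tris(2,6-dimethoxyphenyl)phosphine (5 mol%), 6 (1.2 equiv), THF, rt, argon, dark
Reagents that add atoms: none
Why: Proposed new method: acetate-assisted palladation of the C8'–H bond of 6 gives an alkynyl acetate complex of divalent palladium, which coordinates the C9'≡C10' triple bond of 11 and inserts it syn; the alkynyl group goes to C9' (the methyl-bearing alkyne carbon and electrophilic terminus of the conjugated system ending in the C12 formyl group) and palladium to C10' (a vinylogous enolate position), and protonolysis of the C10'–Pd bond with retention by acetic acid or a second molecule of 6 releases 12 and regenerates the catalyst. The closest known reaction type is the Pd(OAc)2/tris(2,6-dimethoxyphenyl)phosphine cross-addition of terminal alkynes to alk-2-ynoates and ynones, which is syn-specific and places the alkynyl group on the β-carbon; the extension through four double bonds is argued from the known 1,8- to 1,12-additions of organocuprates to polyenynoates, which also attack the remote alkyne carbon. No ring is closed. No stereocentre is formed; the new stereo-element is the 9'E double bond, which follows from syn addition (H and alkynyl cis, hence alkynyl trans to C11') and is set kinetically, which matters because E is not reliably favoured at equilibrium beside a 7',8' triple bond. The step needs regioselectivity (C9' over C10'), which the polarisation by the formyl group and the small methyl terminus should secure. It also needs chemoselectivity over dimerisation of 6 and over addition to C=C or C=O, which the shielding of C7' by the gem-dimethyl and ring methyl groups and the catalyst's preference for the electron-poor alkyne should secure.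

Step 7
Reactants: 12 (2E,4E,6E,8E,10E)-13-[(4R)-4-[(tert-butyldimethylsilyl)oxy]-2,6,6-trimethylcyclohex-1-en-1-yl]-2,7,11-trimethyltrideca-2,4,6,8,10-pentaen-12-ynal
Product: 13 (2E,4E,6E,8E,10E)-13-[(4R)-4-[(tert-butyldimethylsilyl)oxy]-2,6,6-trimethylcyclohex-1-en-1-yl]-2,7,11-trimethyltrideca-2,4,6,8,10-pentaen-12-yn-1-ol
Conditions: NaBH4, MeOH/CH2Cl2, 0 °C
Reagents that add atoms: none
Why: Chemoselective 1,2-reduction of the conjugated aldehyde by borohydride; alkyne, polyene and silyl ether are inert.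

Step 8
Reactants: 13 (2E,4E,6E,8E,10E)-13-[(4R)-4-[(tert-butyldimethylsilyl)oxy]-2,6,6-trimethylcyclohex-1-en-1-yl]-2,7,11-trimethyltrideca-2,4,6,8,10-pentaen-12-yn-1-ol
Product: 14 [(2E,4E,6E,8E,10E)-13-[(4R)-4-[(tert-butyldimethylsilyl)oxy]-2,6,6-trimethylcyclohex-1-en-1-yl]-2,7,11-trimethyltrideca-2,4,6,8,10-pentaen-12-yn-1-yl]triphenylphosphonium bromide
Conditions: PPh3·HBr, CH2Cl2, 0 °C to rt, dark
Reagents that add atoms: triphenylphosphine hydrobromide, Br.c1ccc(cc1)P(c1ccccc1)c1ccccc1
Why: Phosphonium salt formation from a polyenylic alcohol (substitution through the allylic cation, captured by PPh3 at the primary terminus C12), the standard entry to carotenoid Wittig salts; kept cold and short so that the 9'E bond and the silyl ether should survive.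

Step 9
Reactants: 4 (4R)-4-[(tert-butyldimethylsilyl)oxy]-2,6,6-trimethylcyclohex-1-en-1-yl trifluoromethanesulfonate
Product: 15 methyl (4R)-4-[(tert-butyldimethylsilyl)oxy]-2,6,6-trimethylcyclohex-1-ene-1-carboxylate
Conditions: Pd(OAc)2 (5 mol%), PPh3 (10 mol%), CO (1 atm), MeOH, Et3N, DMF, 60 °C
Reagents that add atoms: carbon monoxide, [C-]#[O+]; methanol, CO
Why: Palladium-catalysed methoxycarbonylation of the enol triflate (oxidative addition, CO insertion, methanolysis of the acylpalladium) introduces C7 of the triol half as an ester.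

Step 10
Reactants: 15 methyl (4R)-4-[(tert-butyldimethylsilyl)oxy]-2,6,6-trimethylcyclohex-1-ene-1-carboxylate
Product: 16 [(4R)-4-[(tert-butyldimethylsilyl)oxy]-2,6,6-trimethylcyclohex-1-en-1-yl]methanol
Conditions: iBu2AlH, CH2Cl2, −78 to 0 °C; aq. potassium sodium tartrate
Reagents that add atoms: none
Why: Hydride reduction of the hindered enoate to the allylic alcohol that the directed epoxidation requires; the silyl ether is stable.

Step 11
Reactants: 16 [(4R)-4-[(tert-butyldimethylsilyl)oxy]-2,6,6-trimethylcyclohex-1-en-1-yl]methanol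
Product: 17 [(1S,4S,6S)-4-[(tert-butyldimethylsilyl)oxy]-2,2,6-trimethyl-7-oxabicyclo[4.1.0]heptan-1-yl]methanol
Conditions: Ti(OiPr)4 (20 mol%), L-(+)-diethyl tartrate (24 mol%), tBuOOH, 4 Å molecular sieves, CH2Cl2, −20 °C
Reagents that add atoms: tert-butyl hydroperoxide, CC(C)(C)OO
Why: Sharpless asymmetric epoxidation: by reagent control the L-(+)-tartrate catalyst should deliver oxygen to the C5=C6 face syn to the C3 silyloxy group (the remote C3 centre exerting little bias), which sets the C6 oxygen and places the C5 oxygen for later inversion.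

Step 12
Reactants: 17 [(1S,4S,6S)-4-[(tert-butyldimethylsilyl)oxy]-2,2,6-trimethyl-7-oxabicyclo[4.1.0]heptan-1-yl]methanol
Product: 18 (1S,2R,4S)-4-[(tert-butyldimethylsilyl)oxy]-1-(hydroxymethyl)-2,6,6-trimethylcyclohexane-1,2-diol
Conditions: HClO4 (5 mol%), THF/H2O (3:1), 0 °C
Reagents that add atoms: water, O
Why: Acid-catalysed epoxide hydrolysis: of the two tertiary epoxide carbons, C5 is less hindered and is not deactivated by the adjacent hydroxymethyl group, so water should open the protonated epoxide at C5 with inversion, giving the 5R hydroxyl trans to the retained C6 oxygen under conditions too mild to cleave the secondary silyl ether.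

Step 13
Reactants: 18 (1S,2R,4S)-4-[(tert-butyldimethylsilyl)oxy]-1-(hydroxymethyl)-2,6,6-trimethylcyclohexane-1,2-diol
Product: 19 (1R,2R,4S)-4-[(tert-butyldimethylsilyl)oxy]-1,2-dihydroxy-2,6,6-trimethylcyclohexane-1-carbaldehyde
Conditions: SO3·pyridine, DMSO, iPr2NEt, CH2Cl2, 0 °C
Reagents that add atoms: none
Why: Parikh–Doering oxidation converts the only oxidisable (primary) hydroxyl into the aldehyde; an activated-DMSO oxidant is chosen because it does not cleave 1,2-diols.

Step 14
Reactants: 19 (1R,2R,4S)-4-[(tert-butyldimethylsilyl)oxy]-1,2-dihydroxy-2,6,6-trimethylcyclohexane-1-carbaldehyde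
Product: 20 (1R,2R,4S)-4-[(tert-butyldimethylsilyl)oxy]-2,6,6-trimethyl-1,2-bis[(trimethylsilyl)oxy]cyclohexane-1-carbaldehyde
Conditions: Me3SiOTf, 2,6-lutidine, CH2Cl2, −78 to 0 °C
Reagents that add atoms: trimethylsilyl trifluoromethanesulfonate, C[Si](C)(C)OS(=O)(=O)C(F)(F)F
Why: Silyl triflate silylation of the two tertiary hydroxyls (possible because the aldehyde has no α-hydrogen) prevents retro-aldol cleavage of the β-hydroxy aldehyde and alkoxide formation in the basic olefinations that follow.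

Step 15
Reactants: 20 (1R,2R,4S)-4-[(tert-butyldimethylsilyl)oxy]-2,6,6-trimethyl-1,2-bis[(trimethylsilyl)oxy]cyclohexane-1-carbaldehyde; 21 diethyl (3-cyano-2-methylprop-2-en-1-yl)phosphonate
Product: 23 (2E,4E)-5-[(1R,2R,4S)-4-[(tert-butyldimethylsilyl)oxy]-2,6,6-trimethyl-1,2-bis[(trimethylsilyl)oxy]cyclohexyl]-3-methylpenta-2,4-dienenitrile, via lithium phosphonate carbanion 22 (not isolated)
Conditions: nBuLi, THF, −78 °C; then 20, −78 to 0 °C
Reagents that add atoms: none
Why: Horner–Wadsworth–Emmons reaction with the C5 nitrile phosphonate builds C8–C11 at once; the new C7=C8 bond should form E and the C9=C10 bond mainly E, because the allylic anion equilibrates and the E,E-dienenitrile is favoured (a minor 9Z isomer would be removed by chromatography).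

Step 16
Reactants: 23 (2E,4E)-5-[(1R,2R,4S)-4-[(tert-butyldimethylsilyl)oxy]-2,6,6-trimethyl-1,2-bis[(trimethylsilyl)oxy]cyclohexyl]-3-methylpenta-2,4-dienenitrile
Product: 25 (2E,4E)-5-[(1R,2R,4S)-4-[(tert-butyldimethylsilyl)oxy]-2,6,6-trimethyl-1,2-bis[(trimethylsilyl)oxy]cyclohexyl]-3-methylpenta-2,4-dienal, via N-aluminio aldimine 24 (not isolated)
Conditions: iBu2AlH, CH2Cl2, −78 °C; then wet silica gel, 0 °C
Reagents that add atoms: water, O
Why: Single hydride addition to the nitrile gives an aluminated aldimine that is hydrolysed to the aldehyde on work-up (nitrile-to-aldehyde reduction); silyl ethers and the diene are unaffected.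

Step 17
Reactants: 14 [(2E,4E,6E,8E,10E)-13-[(4R)-4-[(tert-butyldimethylsilyl)oxy]-2,6,6-trimethylcyclohex-1-en-1-yl]-2,7,11-trimethyltrideca-2,4,6,8,10-pentaen-12-yn-1-yl]triphenylphosphonium bromide; 25 (2E,4E)-5-[(1R,2R,4S)-4-[(tert-butyldimethylsilyl)oxy]-2,6,6-trimethyl-1,2-bis[(trimethylsilyl)oxy]cyclohexyl]-3-methylpenta-2,4-dienal
Product: 27 (3S,5R,6R,3'R)-3,3'-bis[(tert-butyldimethylsilyl)oxy]-5,6-bis[(trimethylsilyl)oxy]-7',8'-didehydro-5,6-dihydro-β,β-carotene, via phosphorus ylide 26 (not isolated)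
Conditions: NaN(SiMe3)2, THF, −78 °C; then 25, −78 °C to rt, dark; then EtOAc, 60 °C, dark
Reagents that add atoms: none
Why: Wittig olefination joins C11 and C12; the semi-stabilised polyenyl ylide should give mainly the 11E olefin, and any 11Z isomer is a hindered cis olefin (C10–H against the C13 methyl) that should relax on gentle warming to all-E without moving the 9'E enyne bond.

Step 18
Reactants: 27 (3S,5R,6R,3'R)-3,3'-bis[(tert-butyldimethylsilyl)oxy]-5,6-bis[(trimethylsilyl)oxy]-7',8'-didehydro-5,6-dihydro-β,β-carotene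
Product: 28 (3S,5R,6R,3'R)-7',8'-didehydro-5,6-dihydro-β,β-carotene-3,5,6,3'-tetrol (heteroxanthin, CNP0160593.3)
Conditions: Bu4NF, THF, 0 °C to rt, dark
Reagents that add atoms: none
Why: Fluoride desilylation removes all four silyl ethers under non-acidic conditions, which spares the tertiary allylic C6 hydroxyl and the polyene.

**Compound list**
1 | (4R,6R)-4-hydroxy-2,2,6-trimethylcyclohexan-1-one (actinol) | CC1(C)C[C@H](O)C[C@@H](C)C1=O | starting material
2 | (4R,6R)-4-[(tert-butyldimethylsilyl)oxy]-2,2,6-trimethylcyclohexan-1-one | CC1(C)C[C@H](O[Si](C)(C)C(C)(C)C)C[C@@H](C)C1=O | intermediate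
3 | lithium (4R)-4-[(tert-butyldimethylsilyl)oxy]-2,6,6-trimethylcyclohex-1-en-1-olate | [Li+].CC1=C([O-])C(C)(C)C[C@H](O[Si](C)(C)C(C)(C)C)C1 | intermediate
4 | (4R)-4-[(tert-butyldimethylsilyl)oxy]-2,6,6-trimethylcyclohex-1-en-1-yl trifluoromethanesulfonate | CC1=C(OS(=O)(=O)C(F)(F)F)C(C)(C)C[C@H](O[Si](C)(C)C(C)(C)C)C1 | intermediate
5 | ethynylmagnesium bromide | C#C[Mg]Br | starting material
6 | tert-butyl{[(1R)-4-ethynyl-3,5,5-trimethylcyclohex-3-en-1-yl]oxy}dimethylsilane | CC1=C(C#C)C(C)(C)C[C@H](O[Si](C)(C)C(C)(C)C)C1 | intermediate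
7 | 1-bromobut-2-yne | CC#CCBr | starting material
8 | diethyl but-2-yn-1-ylphosphonate | CC#CCP(=O)(OCC)OCC | intermediate
9 | (2E,4E,6E)-2,7-dimethylocta-2,4,6-trienedial | O=C/C(C)=C/C=C/C=C(C)/C=O | starting material
10 | sodium salt of the α-carbanion of 8 | [Na+].CC#C[CH-]P(=O)(OCC)OCC | intermediate
11 | (2E,4E,6E,8E)-2,7-dimethyldodeca-2,4,6,8-tetraen-10-ynal | CC#C/C=C/C(C)=C/C=C/C=C(C)/C=O | intermediate
12 | (2E,4E,6E,8E,10E)-13-[(4R)-4-[(tert-butyldimethylsilyl)oxy]-2,6,6-trimethylcyclohex-1-en-1-yl]-2,7,11-trimethyltrideca-2,4,6,8,10-pentaen-12-ynal | CC1=C(C#C/C(C)=C/C=C/C(C)=C/C=C/C=C(C)/C=O)C(C)(C)C[C@H](O[Si](C)(C)C(C)(C)C)C1 | intermediate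
13 | (2E,4E,6E,8E,10E)-13-[(4R)-4-[(tert-butyldimethylsilyl)oxy]-2,6,6-trimethylcyclohex-1-en-1-yl]-2,7,11-trimethyltrideca-2,4,6,8,10-pentaen-12-yn-1-ol | CC1=C(C#C/C(C)=C/C=C/C(C)=C/C=C/C=C(C)/CO)C(C)(C)C[C@H](O[Si](C)(C)C(C)(C)C)C1 | intermediate
14 | [(2E,4E,6E,8E,10E)-13-[(4R)-4-[(tert-butyldimethylsilyl)oxy]-2,6,6-trimethylcyclohex-1-en-1-yl]-2,7,11-trimethyltrideca-2,4,6,8,10-pentaen-12-yn-1-yl]triphenylphosphonium bromide | CC1=C(C#C/C(C)=C/C=C/C(C)=C/C=C/C=C(C)/C[P+](c2ccccc2)(c2ccccc2)c2ccccc2)C(C)(C)C[C@H](O[Si](C)(C)C(C)(C)C)C1.[Br-] | intermediate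
15 | methyl (4R)-4-[(tert-butyldimethylsilyl)oxy]-2,6,6-trimethylcyclohex-1-ene-1-carboxylate | CC1=C(C(=O)OC)C(C)(C)C[C@H](O[Si](C)(C)C(C)(C)C)C1 | intermediate
16 | [(4R)-4-[(tert-butyldimethylsilyl)oxy]-2,6,6-trimethylcyclohex-1-en-1-yl]methanol | CC1=C(CO)C(C)(C)C[C@H](O[Si](C)(C)C(C)(C)C)C1 | intermediate
17 | [(1S,4S,6S)-4-[(tert-butyldimethylsilyl)oxy]-2,2,6-trimethyl-7-oxabicyclo[4.1.0]heptan-1-yl]methanol (epoxide syn to the silyloxy group) | CC1(C)C[C@H](O[Si](C)(C)C(C)(C)C)C[C@]2(C)O[C@]12CO | intermediate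
18 | (1S,2R,4S)-4-[(tert-butyldimethylsilyl)oxy]-1-(hydroxymethyl)-2,6,6-trimethylcyclohexane-1,2-diol | OC[C@@]1(O)C(C)(C)C[C@H](O[Si](C)(C)C(C)(C)C)C[C@@]1(C)O | intermediate
19 | (1R,2R,4S)-4-[(tert-butyldimethylsilyl)oxy]-1,2-dihydroxy-2,6,6-trimethylcyclohexane-1-carbaldehyde | O=C[C@@]1(O)C(C)(C)C[C@H](O[Si](C)(C)C(C)(C)C)C[C@@]1(C)O | intermediate
20 | (1R,2R,4S)-4-[(tert-butyldimethylsilyl)oxy]-2,6,6-trimethyl-1,2-bis[(trimethylsilyl)oxy]cyclohexane-1-carbaldehyde | O=C[C@@]1(O[Si](C)(C)C)C(C)(C)C[C@H](O[Si](C)(C)C(C)(C)C)C[C@@]1(C)O[Si](C)(C)C | intermediate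
21 | diethyl (3-cyano-2-methylprop-2-en-1-yl)phosphonate (E/Z mixture) | CCOP(=O)(CC(C)=CC#N)OCC | starting material
22 | lithium salt of the α-carbanion of 21 | [Li+].CCOP(=O)([CH-]C(C)=CC#N)OCC | intermediate
23 | (2E,4E)-5-[(1R,2R,4S)-4-[(tert-butyldimethylsilyl)oxy]-2,6,6-trimethyl-1,2-bis[(trimethylsilyl)oxy]cyclohexyl]-3-methylpenta-2,4-dienenitrile | N#C/C=C(C)/C=C/[C@@]1(O[Si](C)(C)C)C(C)(C)C[C@H](O[Si](C)(C)C(C)(C)C)C[C@@]1(C)O[Si](C)(C)C | intermediate
24 | N-(diisobutylalumino) aldimine of 25 | CC(C)C[Al](CC(C)C)N=C/C=C(C)/C=C/[C@@]1(O[Si](C)(C)C)C(C)(C)C[C@H](O[Si](C)(C)C(C)(C)C)C[C@@]1(C)O[Si](C)(C)C | intermediate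
25 | (2E,4E)-5-[(1R,2R,4S)-4-[(tert-butyldimethylsilyl)oxy]-2,6,6-trimethyl-1,2-bis[(trimethylsilyl)oxy]cyclohexyl]-3-methylpenta-2,4-dienal | O=C/C=C(C)/C=C/[C@@]1(O[Si](C)(C)C)C(C)(C)C[C@H](O[Si](C)(C)C(C)(C)C)C[C@@]1(C)O[Si](C)(C)C | intermediate
26 | triphenylphosphonium ylide derived from 14 | CC1=C(C#C/C(C)=C/C=C/C(C)=C/C=C/C=C(C)/C=P(c2ccccc2)(c2ccccc2)c2ccccc2)C(C)(C)C[C@H](O[Si](C)(C)C(C)(C)C)C1 | intermediate
27 | (3S,5R,6R,3'R)-3,3'-bis[(tert-butyldimethylsilyl)oxy]-5,6-bis[(trimethylsilyl)oxy]-7',8'-didehydro-5,6-dihydro-β,β-carotene | CC1=C(C#C/C(C)=C/C=C/C(C)=C/C=C/C=C(C)/C=C/C=C(C)/C=C/[C@@]2(O[Si](C)(C)C)C(C)(C)C[C@H](O[Si](C)(C)C(C)(C)C)C[C@@]2(C)O[Si](C)(C)C)C(C)(C)C[C@H](O[Si](C)(C)C(C)(C)C)C1 | intermediate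
28 | (3S,5R,6R,3'R)-7',8'-didehydro-5,6-dihydro-β,β-carotene-3,5,6,3'-tetrol (heteroxanthin) | CC1=C(C#C/C(C)=C/C=C/C(C)=C/C=C/C=C(C)/C=C/C=C(C)/C=C/[C@@]2(O)C(C)(C)C[C@H](O)C[C@@]2(C)O)C(C)(C)C[C@H](O)C1 | target

**Count and risks**
Total: 18 steps. Longest linear sequence: 12 steps (1, 2, 9 to 18).

Steps most likely to fail:

1. Step 6 (proposed new method). The alkynylpalladium species may insert the C9'≡C10' bond in the wrong orientation, add to a C=C bond of the polyenal, or simply dimerise 6, because the remote formyl group may activate the triple bond too weakly. Fallback with known chemistry, setting out from 6 and returning at 12: under the same Pd(OAc)2/phosphine catalysis 6 is added to ethyl but-2-ynoate, the directly conjugated acceptor class for which syn cross-addition with the alkynyl group on the β-carbon is established, to give ethyl (2E)-5-[(4R)-4-[(tert-butyldimethylsilyl)oxy]-2,6,6-trimethylcyclohex-1-en-1-yl]-3-methylpent-2-en-4-ynoate F1. Reduction with iBu2AlH gives the allylic alcohol F2. PPh3·HBr in CH2Cl2 at 0 °C gives the C15 phosphonium bromide F3. Wittig reaction of F3 with an excess of dialdehyde 9 (NaOMe, CH2Cl2/MeOH) forms the C11'=C12' bond and gives 12.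

2. Step 12. Ionisation at C5 may lead to elimination or semipinacol ring contraction instead of invertive capture by water, capture may occur with partial retention, or the silyl ether may be lost. Fallback, setting out from 17 and returning at 18: Ti(OiPr)4-mediated opening of the 2,3-epoxy alcohol with benzoic acid, in which the carboxylate is delivered with inversion to C5 (the epoxide carbon remote from the titanium-bound CH2O group), gives the C5 benzoate F4. Methanolysis (K2CO3, MeOH) then gives 18.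

3. Step 8. Acid-promoted ionisation to a delocalised polyenyl cation may scramble double-bond geometry (including 9'E) or cleave the silyl ether before PPh3 captures the cation. Fallback, setting out from 13 and returning at 27 (it replaces steps 8 and 17): Mitsunobu reaction of 13 with 1-phenyl-1H-tetrazole-5-thiol (PPh3, diisopropyl azodicarboxylate) gives the allylic tetrazolyl sulfide F5 by direct displacement without a cation. Oxidation ((NH4)6Mo7O24, H2O2, EtOH, 0 °C) gives the sulfone F6. Julia–Kocienski olefination of F6 with 25 (KN(SiMe3)2, THF, −78 °C) gives 27.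

**Further compounds**
F1 | step 6 | ethyl (2E)-5-[(4R)-4-[(tert-butyldimethylsilyl)oxy]-2,6,6-trimethylcyclohex-1-en-1-yl]-3-methylpent-2-en-4-ynoate | CC1=C(C#C/C(C)=C/C(=O)OCC)C(C)(C)C[C@H](O[Si](C)(C)C(C)(C)C)C1
F2 | step 6 | (2E)-5-[(4R)-4-[(tert-butyldimethylsilyl)oxy]-2,6,6-trimethylcyclohex-1-en-1-yl]-3-methylpent-2-en-4-yn-1-ol | CC1=C(C#C/C(C)=C/CO)C(C)(C)C[C@H](O[Si](C)(C)C(C)(C)C)C1
F3 | step 6 | [(2E)-5-[(4R)-4-[(tert-butyldimethylsilyl)oxy]-2,6,6-trimethylcyclohex-1-en-1-yl]-3-methylpent-2-en-4-yn-1-yl]triphenylphosphonium bromide | CC1=C(C#C/C(C)=C/C[P+](c2ccccc2)(c2ccccc2)c2ccccc2)C(C)(C)C[C@H](O[Si](C)(C)C(C)(C)C)C1.[Br-]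
F4 | step 12 | (1R,2S,5S)-5-[(tert-butyldimethylsilyl)oxy]-2-hydroxy-2-(hydroxymethyl)-1,3,3-trimethylcyclohexyl benzoate | OC[C@@]1(O)C(C)(C)C[C@H](O[Si](C)(C)C(C)(C)C)C[C@@]1(C)OC(=O)c2ccccc2
F5 | step 8 | 5-{[(2E,4E,6E,8E,10E)-13-[(4R)-4-[(tert-butyldimethylsilyl)oxy]-2,6,6-trimethylcyclohex-1-en-1-yl]-2,7,11-trimethyltrideca-2,4,6,8,10-pentaen-12-yn-1-yl]sulfanyl}-1-phenyl-1H-tetrazole | CC1=C(C#C/C(C)=C/C=C/C(C)=C/C=C/C=C(C)/CSc2nnnn2-c3ccccc3)C(C)(C)C[C@H](O[Si](C)(C)C(C)(C)C)C1
F6 | step 8 | 5-{[(2E,4E,6E,8E,10E)-13-[(4R)-4-[(tert-butyldimethylsilyl)oxy]-2,6,6-trimethylcyclohex-1-en-1-yl]-2,7,11-trimethyltrideca-2,4,6,8,10-pentaen-12-yn-1-yl]sulfonyl}-1-phenyl-1H-tetrazole | CC1=C(C#C/C(C)=C/C=C/C(C)=C/C=C/C=C(C)/CS(=O)(=O)c2nnnn2-c3ccccc3)C(C)(C)C[C@H](O[Si](C)(C)C(C)(C)C)C1
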